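Ring numbering used throughout (target numbering): C1 carbonyl, C2 hydroxyl, C3 icosyl, C4 carbonyl, C5 methoxy, C6 hydrogen; C1′ is the benzylic chain carbon.
Retrosynthesis cuts, in order: the C2–O bond (hydroxyquinone from the C2/C3 epoxide of the 3-icosyl-5-methoxyquinone); the C4–O bond together with the ketal C–O bonds at C1 and C4 (quinone from its bisketal, bisketal from the arene); the C1′–C2′ bond of the chain (alkene from an aryl aldehyde and a C19 ylide).
Enabling feature: without the oxygens on C2 and C4 the six-membered ring is a mirror-symmetric 5-icosylresorcinol dimethyl ether (oxygens on C1 and C5, chain on C3). Its C4–H lies para to the C1 methoxy group, so anodic methoxylation can add the missing para oxygen and then ketalise the C1/C4 pair.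
Forward: the chain is joined first (Wittig olefination, then hydrogenation). No ring is formed anywhere; the existing benzene ring is oxidised in place by electrolysis, ketal hydrolysis, nucleophilic epoxidation and acid isomerisation.
Stereochemistry: the target has no stereocentre and no stereogenic double bond. The alkene geometry from the Wittig step is removed by hydrogenation, and the two epoxide centres (racemic, cis by ring fusion) disappear in the last step.

Key step: step 4

Assumption: the side chain is the unbranched twenty-carbon chain written in the SMILES, and the product is drawn as its 2-hydroxy-1,4-quinone tautomer.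

Step 1
Reactants: 1 1-bromononadecane; 2 triphenylphosphine
Product: 3 nonadecyl(triphenyl)phosphonium bromide
Conditions: toluene, reflux, 48 h; crystallise on cooling
Reagents that add atoms: none
Why: SN2 quaternisation of the phosphine by a primary alkyl bromide (phosphonium salt formation), which is routine for long-chain bromides.

Step 2
Reactants: 3 nonadecyl(triphenyl)phosphonium bromide; 4 3,5-dimethoxybenzaldehyde
Product: 6 (Z)-1-(icos-1-en-1-yl)-3,5-dimethoxybenzene (minor E isomer carried along), via nonadecylidene(triphenyl)phosphorane 5 (not isolated)
Conditions: KOtBu, THF, 0 °C; then 4, 0 °C to rt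
Reagents that add atoms: none
Why: Wittig olefination with a non-stabilised ylide, which should add cleanly to the unhindered aryl aldehyde and give mainly the Z alkene; the geometry is of no consequence because step 3 removes it.

Step 3
Reactants: 6 (Z)-1-(icos-1-en-1-yl)-3,5-dimethoxybenzene
Product: 7 1-icosyl-3,5-dimethoxybenzene
Conditions: H2 (1 atm), 10% Pd/C, EtOAc, 40 °C
Reagents that add atoms: none
Why: Heterogeneous catalytic hydrogenation of a disubstituted styrene-type alkene; the arene and its methyl ethers are inert under these conditions.

Step 4
Reactants: 7 1-icosyl-3,5-dimethoxybenzene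
Product: 9 1-icosyl-3,3,5,6,6-pentamethoxycyclohexa-1,4-diene (bis(dimethyl ketal) of 2-icosyl-6-methoxy-1,4-benzoquinone), via 1-icosyl-2,3,5-trimethoxybenzene 8 (not isolated)
Conditions: Pt anode, Pt cathode, undivided cell, 1% KOH in MeOH–THF (3:1), constant current, 15–20 °C, until 7 and 8 are consumed (planned charge about 6 F per mole)
Reagents that add atoms: methanol, CO
Why: Anodic nuclear methoxylation followed by anodic 1,4-addition: one-electron oxidation of 7 at platinum gives the arene radical cation, methoxide adds at C4 (para to the C1 methoxy, ortho to the C5 methoxy), and loss of a second electron and of the C4 proton gives the 1,2,4-trioxygenated arene 8. Compound 8 is oxidised at a lower potential than 7, so its radical cation takes up methoxide at the ipso carbons of the para-dimethoxy pair C1/C4 with loss of a further electron, which gives the non-aromatic bisketal 9 after four electrons and three new C–O bonds (two at C4, one at C1). The closest known reaction type is the anodic oxidation of 1,3-dimethoxybenzene and of 1,2,4-trimethoxybenzenes in methanolic KOH to 2-methoxy-1,4-benzoquinone bis(dimethyl ketals). No ring is closed and no stereocentre is formed. The step needs nuclear attack at C4 and not at C6 or at the benzylic CH2: the adduct from C4 attack is stabilised by the para methoxy group whereas C6 has only ortho methoxy groups, the strongly basic methanol medium favours nuclear addition over side-chain substitution, and the mirror symmetry of 7 makes C2 and C4 the same site. Oxidation should stop at 9 because the bisketal has lost the aromatic π system and is oxidised only at a much higher potential.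

Step 5
Reactants: 9 1-icosyl-3,3,5,6,6-pentamethoxycyclohexa-1,4-diene
Product: 11 2-icosyl-6-methoxy-1,4-benzoquinone, via 3-icosyl-4,4,5-trimethoxycyclohexa-2,5-dien-1-one 10 (not isolated)
Conditions: 1 M aq. H2SO4, THF, rt
Reagents that add atoms: water, O
Why: Acid-catalysed ketal hydrolysis, in which the C1 ketal should ionise first (its cation is stabilised by the C5 methoxy and C3 alkyl groups) to give the vinylogous ester 10 and the C4 ketal follows, while the C5 methoxy group survives as a vinylogous ester of the C1 carbonyl and the non-nucleophilic acid avoids conjugate addition of a counter-ion to the quinone.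

Step 6
Reactants: 11 2-icosyl-6-methoxy-1,4-benzoquinone
Product: 12 racemic 1-icosyl-3-methoxy-7-oxabicyclo[4.1.0]hept-3-ene-2,5-dione (the C2/C3 epoxide of 11)
Conditions: t-BuOOH (in decane), DBU, CH2Cl2, 0 °C
Reagents that add atoms: tert-butyl hydroperoxide, CC(C)(C)OO
Why: Weitz–Scheffer nucleophilic epoxidation, in which the peroxide anion should add at C2 (the unsubstituted β-carbon of the C4 enone) and the enolate closes onto oxygen with loss of tert-butoxide, whereas the C5=C6 bond is deactivated as a vinylogous ester; the two new stereocentres arise as a racemate with the cis relation forced by the three-membered ring and need no control because step 7 removes them.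

Step 7
Reactants: 12 racemic 1-icosyl-3-methoxy-7-oxabicyclo[4.1.0]hept-3-ene-2,5-dione
Product: 13 irisoquin D (2-hydroxy-3-icosyl-5-methoxy-1,4-benzoquinone)
Conditions: conc. H2SO4, 0 °C to rt, 15 min; then ice–water
Reagents that add atoms: none
Why: Acid-catalysed isomerisation of a 2,3-epoxy-1,4-quinone that carries a hydrogen on one epoxide carbon to the 2-hydroxyquinone (the classical oxide-to-hydroxyquinone rearrangement of 2-alkyl-1,4-naphthoquinone oxides), in which enolisation at C2 opens the C3–O bond so that the oxygen stays on C2 next to the chain and the conjugated vinylogous acid forms without change of oxidation level.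

Compound list
1 | 1-bromononadecane | CCCCCCCCCCCCCCCCCCCBr | starting material
2 | triphenylphosphine | c1ccc(cc1)P(c1ccccc1)c1ccccc1 | starting material
3 | nonadecyl(triphenyl)phosphonium bromide | CCCCCCCCCCCCCCCCCCC[P+](c1ccccc1)(c1ccccc1)c1ccccc1.[Br-] | intermediate
4 | 3,5-dimethoxybenzaldehyde | COc1cc(C=O)cc(OC)c1 | starting material
5 | nonadecylidene(triphenyl)phosphorane (ylide, not isolated) | CCCCCCCCCCCCCCCCCCC=P(c1ccccc1)(c1ccccc1)c1ccccc1 | intermediate
6 | (Z)-1-(icos-1-en-1-yl)-3,5-dimethoxybenzene (major isomer drawn; minor E isomer carried along) | CCCCCCCCCCCCCCCCCC/C=C\c1cc(OC)cc(OC)c1 | intermediate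
7 | 1-icosyl-3,5-dimethoxybenzene | CCCCCCCCCCCCCCCCCCCCc1cc(OC)cc(OC)c1 | intermediate
8 | 1-icosyl-2,3,5-trimethoxybenzene (not isolated) | CCCCCCCCCCCCCCCCCCCCc1cc(OC)cc(OC)c1OC | intermediate
9 | 1-icosyl-3,3,5,6,6-pentamethoxycyclohexa-1,4-diene (quinone bisketal) | CCCCCCCCCCCCCCCCCCCCC1=CC(OC)(OC)C=C(OC)C1(OC)OC | intermediate
10 | 3-icosyl-4,4,5-trimethoxycyclohexa-2,5-dien-1-one (monoketal, not isolated) | CCCCCCCCCCCCCCCCCCCCC1=CC(=O)C=C(OC)C1(OC)OC | intermediate
11 | 2-icosyl-6-methoxy-1,4-benzoquinone | CCCCCCCCCCCCCCCCCCCCC1=CC(=O)C=C(OC)C1=O | intermediate
12 | racemic 1-icosyl-3-methoxy-7-oxabicyclo[4.1.0]hept-3-ene-2,5-dione (cis-fused epoxide; one enantiomer drawn) | CCCCCCCCCCCCCCCCCCCC[C@]12O[C@H]1C(=O)C=C(OC)C2=O | intermediate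
13 | irisoquin D, 2-hydroxy-3-icosyl-5-methoxycyclohexa-2,5-diene-1,4-dione | CCCCCCCCCCCCCCCCCCCCC1=C(O)C(=O)C=C(OC)C1=O | target

Total step count: 7. Longest linear sequence: 7 steps (1 to 13); the aldehyde 4 enters in step 2.

Steps most likely to fail

Step 4. The electrolysis may lose site control: the radical cation may be trapped by methoxide at C6 between the two methoxy groups, or may be deprotonated at the benzylic carbon and give side-chain methoxylation. It may also over-oxidise, or stall because the waxy substrate separates from the methanolic electrolyte. In the fallback the first C–O bond is made chemically and only the bisketalisation is left to the anode. Setting out from 7, bromination with NBS in MeCN–CH2Cl2 at 0 °C should occur para to a methoxy group and give 2-bromo-1-icosyl-3,5-dimethoxybenzene F1. Copper-catalysed methoxylation of the aryl bromide (NaOMe, CuBr, MeOH–DMF, 110 °C; Ullmann-type ether synthesis) should give 1-icosyl-2,3,5-trimethoxybenzene 8, now as an isolated compound. Anodic oxidation of 8 in methanolic KOH, the two-electron addition of two methoxides across the para-dimethoxy pair, comes back to the route at 9.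

Step 6. The peroxide anion, or adventitious hydroxide, may attack C5 by addition–elimination and displace the methoxy group, or the base may degrade the quinone, instead of epoxidising the C2=C3 bond. In the fallback the C2 oxygen is brought in under acid. Setting out from 11, Thiele–Winter acetoxylation (Ac2O, cat. H2SO4, rt) should add acetate at C2, the β-carbon of the more electrophilic C4 enone, and give 3-icosyl-5-methoxybenzene-1,2,4-triyl triacetate F2. Acid methanolysis (cat. H2SO4, MeOH–THF, reflux, under N2) should set free 3-icosyl-5-methoxybenzene-1,2,4-triol F3, which is not isolated but oxidised in the same flask with aqueous FeCl3. The route is rejoined at 13, and 12 and step 7 are left out.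

Step 7. In concentrated acid the epoxide may undergo acyl migration with ring contraction, hydration to a diol that does not dehydrate cleanly, or cleavage of the C5 methyl ether. The fallback replaces isomerisation by substitution. Setting out from 12, HCl in dioxane at rt should open the epoxide at C2 (the carbon α to the C1 carbonyl, with inversion) to give racemic trans-5-chloro-6-hydroxy-6-icosyl-2-methoxycyclohex-2-ene-1,4-dione F4, which is not isolated and should lose water to give 2-chloro-3-icosyl-5-methoxy-1,4-benzoquinone F5. Addition–elimination with aqueous NaOH in THF at 0 °C, in which chloride leaves far more readily than methoxide, followed by acidification with dilute HCl comes back to the route at 13.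

Further compounds
F1 | step 4 | 2-bromo-1-icosyl-3,5-dimethoxybenzene | CCCCCCCCCCCCCCCCCCCCc1cc(OC)cc(OC)c1Br
F2 | step 6 | 3-icosyl-5-methoxybenzene-1,2,4-triyl triacetate | CCCCCCCCCCCCCCCCCCCCc1c(OC(C)=O)c(OC(C)=O)cc(OC)c1OC(C)=O
F3 | step 6 | 3-icosyl-5-methoxybenzene-1,2,4-triol | CCCCCCCCCCCCCCCCCCCCc1c(O)c(O)cc(OC)c1O
F4 | step 7 | racemic trans-5-chloro-6-hydroxy-6-icosyl-2-methoxycyclohex-2-ene-1,4-dione (one enantiomer drawn) | CCCCCCCCCCCCCCCCCCCC[C@]1(O)[C@H](Cl)C(=O)C=C(OC)C1=O
F5 | step 7 | 2-chloro-3-icosyl-5-methoxy-1,4-benzoquinone | CCCCCCCCCCCCCCCCCCCCC1=C(Cl)C(=O)C=C(OC)C1=O
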